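**Retrosynthetic overview**

1. Neolinderachalcone 18 ⇐ aldol condensation of benzaldehyde 16 with triphenolic acetophenone 15 ⇐ O-demethylation and Li–Br exchange/acetylation of aryl bromide 12, which already carries both (1R,6R)-3-methyl-6-isopropylcyclohex-2-en-1-yl rings (ring locants used below: C1 aryl-bearing, C2=C3 ring alkene, C6 isopropyl-bearing).
2. 12 ⇐ dialdehyde 8: each isopropyl methine carbon is carried as a formyl carbon (CHO → COCH3 → C(CH3)=CH2 → CH(CH3)2), the activating group of the key step.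
3. 8 ⇐ bis(aryl vinyl carbinol) 3 + two 5-methylhex-5-enal 6 in one pot: in both rings the C1–C6 bond by iridium/amine dual-catalytic allylation and the C2=C3 bond by ring-closing metathesis; the two cyclohexene rings (ring A and ring B) form together, the aromatic ring is bought.
4. Enabling feature: in each cyclohexene ring C1 is a benzylic and allylic methine (Ar–C1H–C2H=C3, a branched aryl–allyl unit), its neighbour C6 bears a carbon that can be a carbonyl carbon, and C2=C3 can be cut into two terminal alkenes; the two rings are related by the twofold axis of the arene (through the acyl-bearing carbon and the opposite C–O), so one operation builds both.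
5. 3 ⇐ dialdehyde 2 ⇐ 2-bromo-1,3,5-trimethoxybenzene 1 (Br reserves the acyl position); 6 ⇐ ethyl 5-oxohexanoate 4.

Key step: step 5

Assumption: in step 5 the (R) amine, paired with the ligand enantiomer that delivers S at C1, is taken to give the (S,S) arms by the accepted facial models of this dual catalysis; both catalysts exist in either mirror-image form, so the amine is exchanged without other change if its sense proves opposite [L = BINOL-derived N-(5H-dibenzo[b,f]azepin-5-yl)phosphoramidite (phosphoramidite–olefin ligand); (R)-A = (R)-2-{bis[3,5-bis(trifluoromethyl)phenyl][(trimethylsilyl)oxy]methyl}pyrrolidine].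

**Route**

Step 1
Reactants: 1 2-bromo-1,3,5-trimethoxybenzene
Product: 2 5-bromo-2,4,6-trimethoxybenzene-1,3-dicarbaldehyde
Conditions: Cl2CHOMe (3 equiv), TiCl4 (4 equiv), CH2Cl2, −10 °C → rt; ice-water
Reagents that add atoms: dichloromethyl methyl ether, COC(Cl)Cl; water, O
Why: Twofold Rieche formylation (electrophilic aromatic substitution); both free positions are ortho/para to three methoxy groups, so the second formylation should still proceed, and the bromide blocks the third position.

Step 2
Reactants: 2 5-bromo-2,4,6-trimethoxybenzene-1,3-dicarbaldehyde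
Product: 3 1,1'-(5-bromo-2,4,6-trimethoxy-1,3-phenylene)bis(prop-2-en-1-ol), racemic and meso forms
Conditions: CH2=CHMgBr (2.6 equiv), THF, −78 → 0 °C; then H2O
Reagents that add atoms: vinylmagnesium bromide, C=C[Mg]Br
Why: Grignard 1,2-addition to both aldehydes; the carbinol centres form unselectively, which does not matter because they are ionised in step 5.

Step 3
Reactants: 4 ethyl 5-oxohexanoate
Product: 5 ethyl 5-methylhex-5-enoate
Conditions: Ph3PCH3Br (1.3 equiv), KOtBu (1.25 equiv), THF, 0 °C → rt
Reagents that add atoms: methyltriphenylphosphonium bromide, C[P+](c1ccccc1)(c1ccccc1)c1ccccc1.[Br-]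
Why: Wittig methylenation; the non-stabilised ylide should react with the ketone and leave the ethyl ester untouched.

Step 4
Reactants: 5 ethyl 5-methylhex-5-enoate
Product: 6 5-methylhex-5-enal
Conditions: i-Bu2AlH (1.05 equiv), CH2Cl2, −78 °C; then aqueous work-up
Reagents that add atoms: none
Why: Partial ester reduction with i-Bu2AlH; the tetrahedral aluminium hemiacetal is stable at −78 °C and releases the aldehyde only on work-up.

Step 5
Reactants: 3 1,1'-(5-bromo-2,4,6-trimethoxy-1,3-phenylene)bis(prop-2-en-1-ol); 6 5-methylhex-5-enal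
Product: 8 (1S,1'S,2S,2'S)-2,2'-(5-bromo-2,4,6-trimethoxy-1,3-phenylene)bis(4-methylcyclohex-3-ene-1-carbaldehyde), via acyclic bis-allylated dialdehyde 7 (not isolated)
Conditions: [Ir(cod)Cl]2 (6 mol%), L (24 mol%, enantiomer chosen for S at the aryl-bearing carbons), (R)-A (30 mol%), (MeO)2P(O)OH (10 mol%), 6 (6 equiv), ClCH2CH2Cl, 25 °C; then Cl2CHCO2H (0.4 equiv), second-generation Hoveyda–Grubbs catalyst (10 mol%), CH2Cl2, 40 °C
Reagents that add atoms: none
Why: With the acid promoter the iridium complex ionises each carbinol of 3 to a cationic (η3-allyl)iridium species bearing two phosphoramidite–olefin ligands, and the enamine from 6 and the chiral amine attacks its aryl-substituted terminus (C1–C6 bond, branched product), after which the ruthenium carbene joins the vinyl group and the 1,1-disubstituted alkene of each arm with loss of ethene (C2=C3 bond). The closest known reaction types are the iridium/amine dual-catalytic α-allylation of linear aldehydes with racemic aryl vinyl carbinols, which tolerates 2,6-dimethoxyaryl groups, and ring-closing metathesis of the resulting 1,7-dienes to trisubstituted cyclohexenes. Each six-membered ring is closed by ring-closing metathesis, which creates no stereocentre. C1 of each ring is set by the iridium ligand in an enantioconvergent substitution (all stereoisomers of 3 pass through the same allyl complexes) and C6 by the amine, which shields one face of the E-enamine, so that together they should give the anti arrangement in both arms. The step needs branched regioselectivity, secured by the ligand and the aryl-stabilised allyl terminus, and catalyst control that outruns metal-free ionisation of the electron-rich carbinols, for which the mild promoter and 25 °C are chosen; because the event happens twice, the minor enantiomer should be largely diverted into a separable meso-type diastereomer. C6 stays epimerisable (α to C=O) until step 8 and trans is the more stable arrangement, so a deficit in diastereoselectivity can still be corrected.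

Step 6
Reactants: 8 (1S,1'S,2S,2'S)-2,2'-(5-bromo-2,4,6-trimethoxy-1,3-phenylene)bis(4-methylcyclohex-3-ene-1-carbaldehyde)
Product: 9 1,1'-{(5-bromo-2,4,6-trimethoxy-1,3-phenylene)bis[(1S,2S)-4-methylcyclohex-3-ene-2,1-diyl]}di(ethan-1-ol), both carbinol epimers
Conditions: MeMgBr (3 equiv), THF, −78 → 0 °C; then H2O
Reagents that add atoms: methylmagnesium bromide, C[Mg]Br
Why: Grignard 1,2-addition, faster than enolisation at low temperature and inert toward the aryl bromide; the new carbinol centres are removed in step 7.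

Step 7
Reactants: 9 1,1'-{(5-bromo-2,4,6-trimethoxy-1,3-phenylene)bis[(1S,2S)-4-methylcyclohex-3-ene-2,1-diyl]}di(ethan-1-ol)
Product: 10 1,1'-{(5-bromo-2,4,6-trimethoxy-1,3-phenylene)bis[(1S,2S)-4-methylcyclohex-3-ene-2,1-diyl]}di(ethan-1-one)
Conditions: Dess–Martin periodinane (2.6 equiv), CH2Cl2, 0 °C → rt
Reagents that add atoms: none
Why: Dess–Martin oxidation of both secondary alcohols under near-neutral conditions that leave the alkenes and the trans ring substitution untouched.

Step 8
Reactants: 10 1,1'-{(5-bromo-2,4,6-trimethoxy-1,3-phenylene)bis[(1S,2S)-4-methylcyclohex-3-ene-2,1-diyl]}di(ethan-1-one)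
Product: 11 1-bromo-2,4,6-trimethoxy-3,5-bis[(1S,6S)-3-methyl-6-(prop-1-en-2-yl)cyclohex-2-en-1-yl]benzene
Conditions: Ph3PCH3Br (4 equiv), KOtBu (3.8 equiv), toluene, 80 °C
Reagents that add atoms: methyltriphenylphosphonium bromide, C[P+](c1ccccc1)(c1ccccc1)c1ccccc1.[Br-]
Why: Wittig methylenation of both methyl ketones; the basic ylide can only equilibrate C6 toward the more stable trans arrangement, which is the one wanted and is fixed once the carbonyl is gone.

Step 9
Reactants: 11 1-bromo-2,4,6-trimethoxy-3,5-bis[(1S,6S)-3-methyl-6-(prop-1-en-2-yl)cyclohex-2-en-1-yl]benzene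
Product: 12 1-bromo-2,4,6-trimethoxy-3,5-bis[(1R,6R)-3-methyl-6-(propan-2-yl)cyclohex-2-en-1-yl]benzene
Conditions: H2 (1 atm), RhCl(PPh3)3 (10 mol%), benzene–EtOH 1:1, rt
Reagents that add atoms: none
Why: Homogeneous hydrogenation with RhCl(PPh3)3 should reduce the 1,1-disubstituted isopropenyl groups and spare the trisubstituted ring alkenes and the aryl bromide; no stereocentre is formed, and the descriptors change only through CIP priorities.

Step 10
Reactants: 12 1-bromo-2,4,6-trimethoxy-3,5-bis[(1R,6R)-3-methyl-6-(propan-2-yl)cyclohex-2-en-1-yl]benzene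
Product: 14 1-{2,4,6-trimethoxy-3,5-bis[(1R,6R)-3-methyl-6-(propan-2-yl)cyclohex-2-en-1-yl]phenyl}ethan-1-one, via aryllithium 13 (not isolated)
Conditions: t-BuLi (2.1 equiv), THF, −78 °C; then MeC(O)N(OMe)Me (3 equiv), −78 → 0 °C; then H2O
Reagents that add atoms: N-methoxy-N-methylacetamide, CON(C)C(C)=O
Why: Bromine–lithium exchange at −78 °C is faster than any deprotonation, and acylation with the Weinreb amide stops at the ketone through the chelated tetrahedral adduct.

Step 11
Reactants: 14 1-{2,4,6-trimethoxy-3,5-bis[(1R,6R)-3-methyl-6-(propan-2-yl)cyclohex-2-en-1-yl]phenyl}ethan-1-one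
Product: 15 1-{2,4,6-trihydroxy-3,5-bis[(1R,6R)-3-methyl-6-(propan-2-yl)cyclohex-2-en-1-yl]phenyl}ethan-1-one
Conditions: NaSEt (12 equiv), DMF, 140 °C; then 1 M HCl to pH 4, 0 °C
Reagents that add atoms: none
Why: SN2 O-demethylation by thiolate, helped by the ortho/para acetyl group that stabilises each phenoxide, under non-acidic conditions so that the ring alkenes cannot cyclise onto the phenols.

Step 12
Reactants: 15 1-{2,4,6-trihydroxy-3,5-bis[(1R,6R)-3-methyl-6-(propan-2-yl)cyclohex-2-en-1-yl]phenyl}ethan-1-one; 16 benzaldehyde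
Product: 18 neolinderachalcone, via aldol adduct 17 (not isolated)
Conditions: LiN(SiMe3)2 (6 equiv), THF, −78 °C; 16 (1.5 equiv), −78 °C → rt; then 1 M HCl to pH 3–4, 0 °C
Reagents that add atoms: none
Why: Polyanion crossed aldol condensation (Claisen–Schmidt type): the phenols are masked as lithium phenoxides, the enolate adds to benzaldehyde and E1cB loss of hydroxide gives the conjugated E enone, while the cold, mildly acidic work-up avoids flavanone closure and acid cyclisation of the terpenoid rings.

**Compound list**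

1 | 2-bromo-1,3,5-trimethoxybenzene | COc1cc(OC)c(Br)c(OC)c1 | starting material
2 | 5-bromo-2,4,6-trimethoxybenzene-1,3-dicarbaldehyde | COc1c(C=O)c(OC)c(Br)c(OC)c1C=O | intermediate
3 | 1,1'-(5-bromo-2,4,6-trimethoxy-1,3-phenylene)bis(prop-2-en-1-ol), racemic and meso forms | COc1c(C(O)C=C)c(OC)c(Br)c(OC)c1C(O)C=C | intermediate
4 | ethyl 5-oxohexanoate | CCOC(=O)CCCC(C)=O | starting material
5 | ethyl 5-methylhex-5-enoate | CCOC(=O)CCCC(C)=C | intermediate
6 | 5-methylhex-5-enal | O=CCCCC(C)=C | intermediate
7 | (2S,2'S,3S,3'S)-3,3'-(5-bromo-2,4,6-trimethoxy-1,3-phenylene)bis[2-(3-methylbut-3-en-1-yl)pent-4-enal] | COc1c([C@@H](C=C)[C@@H](C=O)CCC(C)=C)c(OC)c(Br)c(OC)c1[C@@H](C=C)[C@@H](C=O)CCC(C)=C | intermediate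
8 | (1S,1'S,2S,2'S)-2,2'-(5-bromo-2,4,6-trimethoxy-1,3-phenylene)bis(4-methylcyclohex-3-ene-1-carbaldehyde) | COc1c([C@H]2C=C(C)CC[C@@H]2C=O)c(OC)c(Br)c(OC)c1[C@H]3C=C(C)CC[C@@H]3C=O | intermediate
9 | 1,1'-{(5-bromo-2,4,6-trimethoxy-1,3-phenylene)bis[(1S,2S)-4-methylcyclohex-3-ene-2,1-diyl]}di(ethan-1-ol), both carbinol epimers | COc1c([C@H]2C=C(C)CC[C@@H]2C(C)O)c(OC)c(Br)c(OC)c1[C@H]3C=C(C)CC[C@@H]3C(C)O | intermediate
10 | 1,1'-{(5-bromo-2,4,6-trimethoxy-1,3-phenylene)bis[(1S,2S)-4-methylcyclohex-3-ene-2,1-diyl]}di(ethan-1-one) | COc1c([C@H]2C=C(C)CC[C@@H]2C(C)=O)c(OC)c(Br)c(OC)c1[C@H]3C=C(C)CC[C@@H]3C(C)=O | intermediate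
11 | 1-bromo-2,4,6-trimethoxy-3,5-bis[(1S,6S)-3-methyl-6-(prop-1-en-2-yl)cyclohex-2-en-1-yl]benzene | COc1c([C@H]2C=C(C)CC[C@@H]2C(C)=C)c(OC)c(Br)c(OC)c1[C@H]3C=C(C)CC[C@@H]3C(C)=C | intermediate
12 | 1-bromo-2,4,6-trimethoxy-3,5-bis[(1R,6R)-3-methyl-6-(propan-2-yl)cyclohex-2-en-1-yl]benzene | COc1c([C@H]2C=C(C)CC[C@@H]2C(C)C)c(OC)c(Br)c(OC)c1[C@H]3C=C(C)CC[C@@H]3C(C)C | intermediate
13 | {2,4,6-trimethoxy-3,5-bis[(1R,6R)-3-methyl-6-(propan-2-yl)cyclohex-2-en-1-yl]phenyl}lithium | COc1c([C@H]2C=C(C)CC[C@@H]2C(C)C)c(OC)c([Li])c(OC)c1[C@H]3C=C(C)CC[C@@H]3C(C)C | intermediate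
14 | 1-{2,4,6-trimethoxy-3,5-bis[(1R,6R)-3-methyl-6-(propan-2-yl)cyclohex-2-en-1-yl]phenyl}ethan-1-one | COc1c([C@H]2C=C(C)CC[C@@H]2C(C)C)c(OC)c(C(C)=O)c(OC)c1[C@H]3C=C(C)CC[C@@H]3C(C)C | intermediate
15 | 1-{2,4,6-trihydroxy-3,5-bis[(1R,6R)-3-methyl-6-(propan-2-yl)cyclohex-2-en-1-yl]phenyl}ethan-1-one | CC(=O)c1c(O)c([C@H]2C=C(C)CC[C@@H]2C(C)C)c(O)c([C@H]3C=C(C)CC[C@@H]3C(C)C)c1O | intermediate
16 | benzaldehyde | O=Cc1ccccc1 | starting material
17 | 3-hydroxy-3-phenyl-1-{2,4,6-trihydroxy-3,5-bis[(1R,6R)-3-methyl-6-(propan-2-yl)cyclohex-2-en-1-yl]phenyl}propan-1-one (lithium salt in the flask, carbinol centre unassigned) | OC(CC(=O)c1c(O)c([C@H]2C=C(C)CC[C@@H]2C(C)C)c(O)c([C@H]3C=C(C)CC[C@@H]3C(C)C)c1O)c1ccccc1 | intermediate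
18 | neolinderachalcone, (E)-3-phenyl-1-{2,4,6-trihydroxy-3,5-bis[(1R,6R)-3-methyl-6-(propan-2-yl)cyclohex-2-en-1-yl]phenyl}prop-2-en-1-one | CC1=C[C@H](c2c(O)c(C(=O)/C=C/c3ccccc3)c(O)c([C@H]3C=C(C)CC[C@@H]3C(C)C)c2O)[C@@H](C(C)C)CC1 | target

**Step count and risks**

Total step count: 12. Longest linear sequence: 10 steps (steps 1, 2 and 5–12, from 1).

Steps most likely to fail:

1. Step 5. The very electron-rich carbinols may ionise without the metal, which would erode regio- and enantiocontrol; the second arm may react incompletely; and amine and phosphoramidite in the shared flask may inhibit the ruthenium catalyst. Fallback (chiral-pool Friedel–Crafts terpenylation; sets out from 1, comes back at 12): 1 is alkylated twice with commercial (R)-(−)-α-phellandrene (BF3·OEt2 or TsOH, CH2Cl2, 0 °C). Protonation gives the 1-methyl-4-isopropylcyclohex-2-enyl cation, which the arene should attack at the allyl terminus next to the isopropyl-bearing carbon and anti to that group. The mono-alkylated bromide 2-bromo-1,3,5-trimethoxy-4-[(1R,6R)-3-methyl-6-(propan-2-yl)cyclohex-2-en-1-yl]benzene F1 reacts a second time to give 12. C6 is then bought and C1 relayed from it, at the price of the terpene's optical purity and of isomer separation.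

2. Step 11. The threefold demethylation may stall as negative charge builds up on the ring, and the acetyl group may undergo side reactions at 140 °C. Fallback (deprotection before acylation; sets out from 12, comes back at 15): 12 itself is demethylated with NaSEt (DMF, 150 °C, no ketone present) to 2-bromo-4,6-bis[(1R,6R)-3-methyl-6-(propan-2-yl)cyclohex-2-en-1-yl]benzene-1,3,5-triol F2. Treatment of F2 with t-BuLi (5.2 equiv, THF, −78 °C; three phenoxides, then bromine–lithium exchange) and N-methoxy-N-methylacetamide should then give 15.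

3. Step 12. Enolate formation and addition may be sluggish in the hindered polyanion, the aldol may revert, and the product may close to the flavanone during work-up. Fallback (protect, condense, deprotect; sets out from 15, comes back at 18): 15 is converted with MOMCl/i-Pr2NEt into 1-{2,4,6-tris(methoxymethoxy)-3,5-bis[(1R,6R)-3-methyl-6-(propan-2-yl)cyclohex-2-en-1-yl]phenyl}ethan-1-one F3. Classical Claisen–Schmidt condensation with 16 (KOH, EtOH, rt) gives (E)-3-phenyl-1-{2,4,6-tris(methoxymethoxy)-3,5-bis[(1R,6R)-3-methyl-6-(propan-2-yl)cyclohex-2-en-1-yl]phenyl}prop-2-en-1-one F4, and brief HCl/MeOH at rt releases 18.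

**Further compounds**

F1 | step 5 | 2-bromo-1,3,5-trimethoxy-4-[(1R,6R)-3-methyl-6-(propan-2-yl)cyclohex-2-en-1-yl]benzene | COc1cc(OC)c(Br)c(OC)c1[C@H]1C=C(C)CC[C@@H]1C(C)C
F2 | step 11 | 2-bromo-4,6-bis[(1R,6R)-3-methyl-6-(propan-2-yl)cyclohex-2-en-1-yl]benzene-1,3,5-triol | Oc1c([C@H]2C=C(C)CC[C@@H]2C(C)C)c(O)c(Br)c(O)c1[C@H]3C=C(C)CC[C@@H]3C(C)C
F3 | step 12 | 1-{2,4,6-tris(methoxymethoxy)-3,5-bis[(1R,6R)-3-methyl-6-(propan-2-yl)cyclohex-2-en-1-yl]phenyl}ethan-1-one | CC(=O)c1c(OCOC)c([C@H]2C=C(C)CC[C@@H]2C(C)C)c(OCOC)c([C@H]3C=C(C)CC[C@@H]3C(C)C)c1OCOC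
F4 | step 12 | (E)-3-phenyl-1-{2,4,6-tris(methoxymethoxy)-3,5-bis[(1R,6R)-3-methyl-6-(propan-2-yl)cyclohex-2-en-1-yl]phenyl}prop-2-en-1-one | O=C(/C=C/c1ccccc1)c1c(OCOC)c([C@H]2C=C(C)CC[C@@H]2C(C)C)c(OCOC)c([C@H]3C=C(C)CC[C@@H]3C(C)C)c1OCOC
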